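**Plan**
1. The side-chain backbone is numbered C1'–C32' from the ring. The retrosynthesis first restores two O-methyl groups, so the quinone ring becomes an aromatic 1,4-dimethoxynaphthalene. It then cuts the sp2–sp3 bond C17'–C18' at mid-chain, then C16'–C17', then ring C3–C1'. In the other half it cuts C18'–I, C19'–CH3 and the farnesyl–propargyl bond.
2. Enabling feature: the chain repeats a 1,5-diene, so C17' is a primary homoallylic CH2 lying between the CH2 C16' and the vinyl CH C18'. A radical at C17' comes from the 4-methylalk-4-enoic acid that is one carbon longer. That radical can reach C14'=C15' only by reversible 3-exo closure, and no other alkene lies within five- or six-ring reach, so it survives until an alkenylnickel formed at C18' captures it.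
3. Helpers: the quinone ring would be reduced at the cathode and would trap radicals, so it is carried as the dimethyl ether. The acid is carried as its N-hydroxyphthalimide ester. This ester leaves as CO2 and phthalimide in the key step, and the methyl groups leave in the last step.
4. Forward order: C15 bromide + C3 silylpropyne → enyne → C19 (E)-alkenyl iodide. Menadione → bromodimethoxynaphthalene, joined to the C20 bromide. Then terminal oxidation, bromide, C2 acid, active ester, electrolysis and oxidation to the quinone.
5. Stereochemistry: there are no stereocentres. Five E alkenes are bought (two in farnesyl bromide, three in geranylgeraniol). C14'=C15' becomes E in the E-selective SeO2 oxidation, and C18'=C19' becomes E by syn-carboalumination. All later steps retain geometry.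

Key step: step 12

Assumption: commercial (2E,6E)-farnesyl bromide and (2E,6E,10E)-geranylgeraniol are used as the geometrically pure all-E isomers.

**Route**

Step 1
Reactants: 1 (2E,6E)-farnesyl bromide; 2 1-(trimethylsilyl)propyne
Product: 4 trimethyl[(5E,9E)-6,10,14-trimethylpentadeca-5,9,13-trien-1-yn-1-yl]silane, via 3-lithio-1-(trimethylsilyl)propyne 3 (not isolated)
Conditions: 2, n-BuLi, THF, −78 → −20 °C; then 1, −78 °C → rt
Reagents that add atoms: none
Why: Propargylic lithiation followed by SN2 alkylation of the primary allylic bromide is a standard route to 1,5-enynes, because the silyl group steers attack to the CH2 terminus and both E alkenes stay untouched.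

Step 2
Reactants: 4 silylated enyne
Product: 5 (5E,9E)-6,10,14-trimethylpentadeca-5,9,13-trien-1-yne
Conditions: K2CO3 (cat.), MeOH/THF, rt
Reagents that add atoms: none
Why: Base-catalysed protodesilylation cleaves only the alkynyl C–Si bond by methanolysis.

Step 3
Reactants: 5 terminal enyne
Product: 7 (1E,5E,9E)-1-iodo-2,6,10,14-tetramethylpentadeca-1,5,9,13-tetraene, via (E)-alkenyl(dimethyl)alane 6 (not isolated)
Conditions: Me3Al, Cp2ZrCl2 (cat.), CH2Cl2, 0 °C → rt; then I2, THF, −30 → 0 °C
Reagents that add atoms: trimethylaluminium C[Al](C)C; iodine II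
Why: Negishi carboalumination adds CH3 and Al syn across the terminal alkyne with Al at the terminus, and iodinolysis with retention should give the (E)-iodide while the trisubstituted alkenes stay inert.

Step 4
Reactants: 8 menadione (2-methyl-1,4-naphthoquinone)
Product: 10 1,4-dimethoxy-2-methylnaphthalene, via menadiol 9 (not isolated)
Conditions: Na2S2O4, Bu4NBr (cat.), THF/H2O, rt; then KOH aq, Me2SO4, rt, N2
Reagents that add atoms: dimethyl sulfate COS(=O)(=O)OC
Why: Dithionite reduction and Williamson O-methylation in one flask (reductive methylation) mask the redox-active ring as an aromatic diether.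

Step 5
Reactants: 10 1,4-dimethoxy-2-methylnaphthalene
Product: 11 2-bromo-1,4-dimethoxy-3-methylnaphthalene
Conditions: Br2, CH2Cl2, 0 °C
Reagents that add atoms: bromine BrBr
Why: Electrophilic aromatic bromination goes to the only free position of the ring that carries both methoxy groups.

Step 6
Reactants: 12 (2E,6E,10E)-geranylgeraniol
Product: 13 (2E,6E,10E)-geranylgeranyl bromide
Conditions: PBr3, Et2O, −10 → 0 °C, used crude
Reagents that add atoms: phosphorus tribromide BrP(Br)Br
Why: Bromide displaces the intermediate phosphite ester by SN2 at low temperature, the standard conversion of polyprenols into bromides without allylic transposition or E/Z erosion.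

Step 7
Reactants: 11 bromodimethoxynaphthalene; 13 geranylgeranyl bromide
Product: 16 2-[(2E,6E,10E)-3,7,11,15-tetramethylhexadeca-2,6,10,14-tetraen-1-yl]-1,4-dimethoxy-3-methylnaphthalene, via aryllithium 14 (not isolated), via arylcopper 15 (not isolated)
Conditions: 11, n-BuLi, THF, −78 °C; CuBr·SMe2, −78 → −40 °C; then 13, −40 °C → rt
Reagents that add atoms: none
Why: Bromine–lithium exchange and transmetalation to copper give a soft aryl nucleophile, and this arylcopper allylation displaces the γ,γ-disubstituted allylic bromide at its α-carbon so that C2'=C3' stays E.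

Step 8
Reactants: 16 geranylgeranyl dimethoxynaphthalene
Product: 17 (2E,6E,10E,14E)-16-(1,4-dimethoxy-3-methylnaphthalen-2-yl)-2,6,10,14-tetramethylhexadeca-2,6,10,14-tetraen-1-ol
Conditions: SeO2 (cat.), t-BuOOH, salicylic acid (cat.), CH2Cl2, 0 °C → rt, stopped at partial conversion, 16 recycled
Reagents that add atoms: tert-butyl hydroperoxide CC(C)(C)OO (oxygen relayed through selenium dioxide O=[Se]=O)
Why: Riley allylic oxidation (ene reaction, then [2,3]-sigmatropic shift) prefers the least hindered terminal gem-dimethyl alkene and oxygenates only the methyl trans to the chain, which fixes C14'=C15' as E.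

Step 9
Reactants: 17 terminal allylic alcohol
Product: 18 2-[(2E,6E,10E,14E)-16-bromo-3,7,11,15-tetramethylhexadeca-2,6,10,14-tetraen-1-yl]-1,4-dimethoxy-3-methylnaphthalene
Conditions: PBr3, Et2O, −10 → 0 °C
Reagents that add atoms: phosphorus tribromide BrP(Br)Br
Why: The same SN2 bromination of a primary allylic alcohol as in step 6 applies here, and neither the aryl ethers nor the trisubstituted alkenes react at this temperature.

Step 10
Reactants: 18 terminal allylic bromide; 19 acetic acid
Product: 21 (4E,8E,12E,16E)-18-(1,4-dimethoxy-3-methylnaphthalen-2-yl)-4,8,12,16-tetramethyloctadeca-4,8,12,16-tetraenoic acid, via dilithioacetate 20 (not isolated)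
Conditions: 19, LiN(iPr)2 (2 equiv, commercial solution), THF/DMPU, 0 °C → rt; then 18, 0 °C → rt; 1 M HCl work-up
Reagents that add atoms: none
Why: Alkylation of a carboxylic acid dianion by SN2 at the primary allylic bromide adds C17' and the carboxyl carbon at once and delivers the free acid without a hydrolysis step.

Step 11
Reactants: 21 tetraenoic acid
Product: 22 1,3-dioxoisoindolin-2-yl ester of acid 21
Conditions: N-hydroxyphthalimide, DIC, DMAP (cat.), CH2Cl2, rt
Reagents that add atoms: N-hydroxyphthalimide O=C1c2ccccc2C(=O)N1O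
Why: Steglich-type carbodiimide esterification installs the electron-accepting phthalimide ester under neutral conditions that the polyene tolerates.

Step 12
Reactants: 22 N-hydroxyphthalimide ester; 7 (E)-alkenyl iodide
Product: 23 2-[(2E,6E,10E,14E,18E,22E,26E)-3,7,11,15,19,23,27,31-octamethyldotriaconta-2,6,10,14,18,22,26,30-octaen-1-yl]-1,4-dimethoxy-3-methylnaphthalene
Conditions: NiCl2·6H2O (cat.), 2,2'-bipyridine (cat.), AgNO3 (0.3 equiv), LiCl, DMF/THF, undivided cell, Mg anode, reticulated vitreous carbon cathode, constant current, rt; 7 in slight excess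
Reagents that add atoms: none
Why: At the cathode, coated with silver nanoparticles plated from AgNO3, the divalent nickel–bipyridine complex is reduced to low-valent nickel, which inserts into the C–I bond of 7 with retention to give an (E)-alkenylnickel species. One-electron transfer to the phthalimide ring of 22 breaks the N–O bond, CO2 leaves, and the primary radical at C17' is caught by the alkenylnickel to give a trivalent nickel species whose reductive elimination forms C17'–C18', the Mg anode supplying the two electrons. The closest known reaction type is the nickel-electrocatalytic decarboxylative alkenylation of N-hydroxyphthalimide esters with alkenyl iodides, which has been applied to this same skipped-diene junction in polyprenoid chains. No ring is closed and no stereocentre is formed; the only stereochemical demand is retention of E geometry at C18'=C19', which stereoretentive oxidative addition and reductive elimination at nickel secure. The step needs cross-coupling over homocoupling and a radical that does not cyclise: the excess of 7 and current-limited radical generation serve the first need, and the 1,5-diene spacing serves the second, since C17' reaches C14'=C15' only by reversible 3-exo closure and C10'=C11' only through a strained seven-membered ring holding an E alkene. The dimethoxynaphthalene ring is inert at both electrodes because the Mg anode is oxidised far more easily, whereas the free quinone would be reduced before nickel and would trap the radical.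

Step 13
Reactants: 23 menaquinol-8 dimethyl ether
Product: 24 menaquinone-8
Conditions: (NH4)2Ce(NO3)6, MeCN/CH2Cl2/H2O, 0 °C
Reagents that add atoms: water O
Why: Oxidative demethylation by tetravalent cerium takes two electrons from the electron-rich ring, water attacks, two methanol molecules leave, and the 1,4-quinone should form faster than the isolated trisubstituted alkenes are touched.

**Compound list**
1 | (2E,6E)-farnesyl bromide, (2E,6E)-1-bromo-3,7,11-trimethyldodeca-2,6,10-triene | CC(C)=CCC/C(C)=C/CC/C(C)=C/CBr | starting material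
2 | 1-(trimethylsilyl)propyne | CC#C[Si](C)(C)C | starting material
3 | 3-lithio-1-(trimethylsilyl)propyne | [Li]CC#C[Si](C)(C)C | intermediate
4 | trimethyl[(5E,9E)-6,10,14-trimethylpentadeca-5,9,13-trien-1-yn-1-yl]silane | CC(C)=CCC/C(C)=C/CC/C(C)=C/CCC#C[Si](C)(C)C | intermediate
5 | (5E,9E)-6,10,14-trimethylpentadeca-5,9,13-trien-1-yne | CC(C)=CCC/C(C)=C/CC/C(C)=C/CCC#C | intermediate
6 | dimethyl[(1E,5E,9E)-2,6,10,14-tetramethylpentadeca-1,5,9,13-tetraen-1-yl]alane | CC(C)=CCC/C(C)=C/CC/C(C)=C/CC/C(C)=C/[Al](C)C | intermediate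
7 | (1E,5E,9E)-1-iodo-2,6,10,14-tetramethylpentadeca-1,5,9,13-tetraene | CC(C)=CCC/C(C)=C/CC/C(C)=C/CC/C(C)=C/I | intermediate
8 | menadione, 2-methyl-1,4-naphthoquinone | CC1=CC(=O)c2ccccc2C1=O | starting material
9 | menadiol, 2-methylnaphthalene-1,4-diol | Cc1cc(O)c2ccccc2c1O | intermediate
10 | 1,4-dimethoxy-2-methylnaphthalene | COc1cc(C)c(OC)c2ccccc12 | intermediate
11 | 2-bromo-1,4-dimethoxy-3-methylnaphthalene | COc1c(C)c(Br)c(OC)c2ccccc12 | intermediate
12 | (2E,6E,10E)-geranylgeraniol | CC(C)=CCC/C(C)=C/CC/C(C)=C/CC/C(C)=C/CO | starting material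
13 | (2E,6E,10E)-geranylgeranyl bromide | CC(C)=CCC/C(C)=C/CC/C(C)=C/CC/C(C)=C/CBr | intermediate
14 | (1,4-dimethoxy-3-methylnaphthalen-2-yl)lithium | [Li]c1c(C)c(OC)c2ccccc2c1OC | intermediate
15 | (1,4-dimethoxy-3-methylnaphthalen-2-yl)copper | [Cu]c1c(C)c(OC)c2ccccc2c1OC | intermediate
16 | 2-[(2E,6E,10E)-geranylgeranyl]-1,4-dimethoxy-3-methylnaphthalene (menaquinol-4 dimethyl ether) | CC(C)=CCC/C(C)=C/CC/C(C)=C/CC/C(C)=C/Cc1c(C)c(OC)c2ccccc2c1OC | intermediate
17 | (2E,6E,10E,14E)-16-(1,4-dimethoxy-3-methylnaphthalen-2-yl)-2,6,10,14-tetramethylhexadeca-2,6,10,14-tetraen-1-ol | OC/C(C)=C/CC/C(C)=C/CC/C(C)=C/CC/C(C)=C/Cc1c(C)c(OC)c2ccccc2c1OC | intermediate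
18 | 2-[(2E,6E,10E,14E)-16-bromo-3,7,11,15-tetramethylhexadeca-2,6,10,14-tetraen-1-yl]-1,4-dimethoxy-3-methylnaphthalene | BrC/C(C)=C/CC/C(C)=C/CC/C(C)=C/CC/C(C)=C/Cc1c(C)c(OC)c2ccccc2c1OC | intermediate
19 | acetic acid | CC(=O)O | starting material
20 | dilithioacetate (acetic acid dianion, dilithium salt) | [Li]CC(=O)O[Li] | intermediate
21 | (4E,8E,12E,16E)-18-(1,4-dimethoxy-3-methylnaphthalen-2-yl)-4,8,12,16-tetramethyloctadeca-4,8,12,16-tetraenoic acid | OC(=O)CC/C(C)=C/CC/C(C)=C/CC/C(C)=C/CC/C(C)=C/Cc1c(C)c(OC)c2ccccc2c1OC | intermediate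
22 | 1,3-dioxoisoindolin-2-yl (4E,8E,12E,16E)-18-(1,4-dimethoxy-3-methylnaphthalen-2-yl)-4,8,12,16-tetramethyloctadeca-4,8,12,16-tetraenoate | O=C(CC/C(C)=C/CC/C(C)=C/CC/C(C)=C/CC/C(C)=C/Cc1c(C)c(OC)c2ccccc2c1OC)ON1C(=O)c2ccccc2C1=O | intermediate
23 | 2-[(all-E)-octaprenyl]-1,4-dimethoxy-3-methylnaphthalene (menaquinol-8 dimethyl ether) | CC(C)=CCC/C(C)=C/CC/C(C)=C/CC/C(C)=C/CC/C(C)=C/CC/C(C)=C/CC/C(C)=C/CC/C(C)=C/Cc1c(C)c(OC)c2ccccc2c1OC | intermediate
24 | menaquinone-8 | CC(C)=CCC/C(C)=C/CC/C(C)=C/CC/C(C)=C/CC/C(C)=C/CC/C(C)=C/CC/C(C)=C/CC/C(C)=C/CC1=C(C)C(=O)c2ccccc2C1=O | target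

**Step count**
Total steps: 13. Longest linear sequence: 9 steps (4, 5, 7, 8, 9, 10, 11, 12, 13).

**Steps most likely to fail**

Step 12. The radical may be quenched by hydrogen abstraction before nickel captures it. The alkenyl iodide may homocouple. The two very lipophilic partners may also dissolve poorly in the electrolyte and foul the cathode.
The fallback replaces the radical electrolysis by a two-electron B-alkyl Suzuki–Miyaura coupling. It sets out from 17 and 7 and comes back at 23.
- Alcohol 17 is oxidised with MnO2 in CH2Cl2 to the (E)-enal F1.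
- Wittig methylenation with Ph3P=CH2 in THF gives the terminal 1,3-diene F2.
- 9-BBN-H hydroborates only the monosubstituted vinyl group and gives the homoallylic B-alkyl-9-BBN F3.
- F3 is coupled in the same flask with 7 under PdCl2(dppf), Cs2CO3 and DMF/THF/H2O, with retention of the iodide geometry, to give 23.

Step 8. Site selectivity between the terminal alkene and the three internal alkenes may be poor, and over-oxidation past the alcohol stage may occur.
The fallback moves the terminal functionalisation to an aqueous halohydrin reaction, in which coiling of the chain exposes only its end, and lets a [3,3] shift set the alkene geometry. It sets out from 16, comes back at 21, and makes steps 9 and 10 unnecessary.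
- NBS in THF/H2O at 0 °C gives the terminal bromohydrin F4.
- K2CO3 in MeOH closes it to the terminal epoxide F5.
- Al(OiPr)3 in refluxing toluene isomerises it to the isopropenyl carbinol F6.
- Johnson–Claisen rearrangement with triethyl orthoacetate and catalytic propionic acid at 140 °C passes through a chair with the chain equatorial and gives the (E)-ethyl ester F7.
- LiOH in THF/H2O hydrolyses F7 to 21.
- The racemic carbinol centre of F4 to F6 is erased in the rearrangement.

Step 10. The sparingly soluble and strongly basic dianion may react sluggishly, may eliminate HBr from the bromide, or may lead to double alkylation.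
The fallback uses a soft stabilised carbanion in a malonic ester synthesis. It sets out from 18 and comes back at 21.
- Dimethyl malonate and NaH in THF alkylate 18 to the malonate diester F8.
- KOH in MeOH/H2O gives the malonic acid F9.
- Heating F9 in pyridine removes one carboxyl group by decarboxylation and gives 21.

**Further compounds**
F1 | step 12 | (2E,6E,10E,14E)-16-(1,4-dimethoxy-3-methylnaphthalen-2-yl)-2,6,10,14-tetramethylhexadeca-2,6,10,14-tetraenal | O=C/C(C)=C/CC/C(C)=C/CC/C(C)=C/CC/C(C)=C/Cc1c(C)c(OC)c2ccccc2c1OC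
F2 | step 12 | 2-[(2E,6E,10E,14E)-3,7,11,15-tetramethylheptadeca-2,6,10,14,16-pentaen-1-yl]-1,4-dimethoxy-3-methylnaphthalene | C=C/C(C)=C/CC/C(C)=C/CC/C(C)=C/CC/C(C)=C/Cc1c(C)c(OC)c2ccccc2c1OC
F3 | step 12 | 9-[(3E,7E,11E,15E)-17-(1,4-dimethoxy-3-methylnaphthalen-2-yl)-3,7,11,15-tetramethylheptadeca-3,7,11,15-tetraen-1-yl]-9-borabicyclo[3.3.1]nonane | B1(CC/C(C)=C/CC/C(C)=C/CC/C(C)=C/CC/C(C)=C/Cc3c(C)c(OC)c4ccccc4c3OC)C2CCCC1CCC2
F4 | step 8 | (6E,10E,14E)-3-bromo-16-(1,4-dimethoxy-3-methylnaphthalen-2-yl)-2,6,10,14-tetramethylhexadeca-6,10,14-trien-2-ol (racemic) | CC(C)(O)C(Br)CC/C(C)=C/CC/C(C)=C/CC/C(C)=C/Cc1c(C)c(OC)c2ccccc2c1OC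
F5 | step 8 | 2-[(2E,6E,10E)-14,15-epoxy-3,7,11,15-tetramethylhexadeca-2,6,10-trien-1-yl]-1,4-dimethoxy-3-methylnaphthalene (racemic) | CC1(C)OC1CC/C(C)=C/CC/C(C)=C/CC/C(C)=C/Cc1c(C)c(OC)c2ccccc2c1OC
F6 | step 8 | (6E,10E,14E)-16-(1,4-dimethoxy-3-methylnaphthalen-2-yl)-2,6,10,14-tetramethylhexadeca-1,6,10,14-tetraen-3-ol (racemic) | C=C(C)C(O)CC/C(C)=C/CC/C(C)=C/CC/C(C)=C/Cc1c(C)c(OC)c2ccccc2c1OC
F7 | step 8 | ethyl (4E,8E,12E,16E)-18-(1,4-dimethoxy-3-methylnaphthalen-2-yl)-4,8,12,16-tetramethyloctadeca-4,8,12,16-tetraenoate | CCOC(=O)CC/C(C)=C/CC/C(C)=C/CC/C(C)=C/CC/C(C)=C/Cc1c(C)c(OC)c2ccccc2c1OC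
F8 | step 10 | dimethyl 2-[(2E,6E,10E,14E)-16-(1,4-dimethoxy-3-methylnaphthalen-2-yl)-2,6,10,14-tetramethylhexadeca-2,6,10,14-tetraen-1-yl]malonate | COC(=O)C(C(=O)OC)C/C(C)=C/CC/C(C)=C/CC/C(C)=C/CC/C(C)=C/Cc1c(C)c(OC)c2ccccc2c1OC
F9 | step 10 | 2-[(2E,6E,10E,14E)-16-(1,4-dimethoxy-3-methylnaphthalen-2-yl)-2,6,10,14-tetramethylhexadeca-2,6,10,14-tetraen-1-yl]malonic acid | OC(=O)C(C(=O)O)C/C(C)=C/CC/C(C)=C/CC/C(C)=C/CC/C(C)=C/Cc1c(C)c(OC)c2ccccc2c1OC
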